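The data come from a simulation for an exercise; noise was put on by code.

The flask holds partner for 70.0 % of its substrate, and with partner charged below substrate, it is the limiting reagent, so that figure is the ceiling on the target.

| flask | substrate | partner | capture agent | free catalyst | remark | time |
|---|---|---|---|---|---|---|
| ochre | 0.050 M | 0.023 M | 2.5 mM | 8 mM | run made earlier |  |
| violet | 0.050 M | 0.053 M | 2.5 mM | 8 mM | run made earlier |  |
| teal | 0.050 M | 0.035 M | 3.8 mM | 8 mM | run made earlier |  |
| flask | 0.050 M | 0.0350 M | 2.50 mM | 8.0 mM |  | 15 min |

| run | time / min | target / % | crystals / % | catalyst intermediate B / % |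
|---|---|---|---|---|
| ochre | 1.33 | 40.7 | 41.2 | 4.0 |
| ochre | 2.00 | 42.0 | 40.9 | 6.9 |
| ochre | 3.00 | 41.4 | 42.1 | 8.8 |
| ochre | 5.00 | 42.1 | 40.1 | 8.8 |
| ochre | 10.0 | 42.3 | 40.1 | 8.7 |
| ochre | 15.0 | 41.5 | 39.2 | 8.9 |
| violet | 2.50 | 68.0 | 66.9 | 0 |
| violet | 5.00 | 88.7 | 87.2 | 0.3 |
| violet | 8.00 | 93.9 | 91.4 | 0 |
| violet | 10.0 | 94.9 | 94.6 | 0 |
| violet | 12.0 | 95.4 | 93.1 | 0.2 |
| violet | 15.0 | 96.3 | 93.7 | 0.3 |
| teal | 3.00 | 62.6 | 61.5 | 2.2 |
| teal | 6.00 | 63.3 | 62.0 | 6.6 |
| teal | 10.0 | 62.0 | 62.9 | 6.7 |
| teal | 12.0 | 62.8 | 61.7 | 7.2 |
| teal | 15.0 | 62.7 | 62.5 | 7.4 |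

(readings scatter by 0.5 percentage points)

* the target in the flask at 15 min, as a percentage of the substrate charged
* the crystals in the flask at 15 min, as a percentage of the substrate charged
* the catalyst intermediate B in the flask at 15 min, as a percentage of the substrate charged

- amounts and yields of target count crystals too
- given per volume of solution although it is solid: crystals
- the numbers in the tables scatter by 0.5 percentage points (one standard deviation)

The teal run's target, with the flask's partner but more capture agent, reads flat from 3.00 min, so the flask at 15 min should stand on a plateau too. The teal run's target reads 3.66 mM short of its partner, less than its 3.8 mM of capture agent. Taking one partner per capture agent, the flask's floor is 65.0 %.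

The ceiling tightens by working with what is left. The ochre run's target averages 41.7 %, so 13.3 % is that run's reading of the fraction left: the share of the capture agent's charge unspent once partner is gone, with the scatter of the readings on it. The flask is the ochre recipe with more partner, so its fraction left should stand lower, which by this reading puts the flask's target below 65.7 %. The forecast, holding that “the capture agent removes about its own amount of partner”, gives 65.4 % target, inside this bracket, with 64.3 % crystals and 7.1 % catalyst intermediate B.

The flask gives 65.4 % target, 64.4 % crystals and 8.45 % catalyst intermediate B.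

    substrate + free catalyst → catalyst intermediate A (k = 1.80 L mol⁻¹ s⁻¹)
    partner + catalyst intermediate B → catalyst intermediate C (k = 190 L mol⁻¹ s⁻¹)
    catalyst intermediate A ⇌ catalyst intermediate B (K = 2.90, k = 1.00 s⁻¹)
    crystals ⇌ target, rate k4*(cs4 - [target]) while solid is left; crystals form when [target] > cs4 (solubility = 0.500 mM, k = 2.20 s⁻¹)
    catalyst intermediate C → free catalyst + target (k = 0.250 s⁻¹)
    catalyst intermediate C + capture agent → trapped intermediate (k = 20.0 L mol⁻¹ s⁻¹)

The flask's capture agent stands at 7.3 % of its charge at 15.0 min, below the ochre reading. The flask's target moves by 5 points at 0.0325 M or 0.0375 M of partner, the other charges and the time held. A neighbouring flask with 0.0088 M of partner has less than ochre, so its fraction left should stand above the ochre reading, and its target between 13.3 % and 17.6 %. That neighbour gives 15.3 % target, with 54.2 % of its capture agent left.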